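**Retrosynthetic overview**
1. Ring C is made last by forming the C2–C3 bond: a chiral phosphoric acid should contract the seven-membered benzylidene acetal 12 (a 2-aryl-4H-1,3-benzodioxepin-5-one) to the 3-hydroxychroman-4-one, setting C2 and C3 and giving the unprotected target directly.
2. Enabling feature: the 4'-hydroxyl of ring B is para to C2, so C2 can ionise to a para-quinone methide; the C3 oxygen is the internal leaving group of the C2 acetal and, once freed, sits next to the C4 carbonyl, whose enol makes C3 nucleophilic; O1 and C4 are ortho on ring A, so C3 and C2 close a six-membered ring.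
3. Acetal 12 is cut at its two C2–O bonds into ketol 6 (ring A) and aldehyde 9 (ring B), joined by transacetalisation and then desilylated.
4. 6 comes from 1-(5-bromo-2,4-dihydroxyphenyl)ethan-1-one (O4 silylation, Rubottom oxidation, Stille prenylation); 9 from 3-bromo-4-hydroxybenzaldehyde (silylation, Stille prenylation).
5. Ring order: rings A and B are bought as benzene rings; the temporary seven-membered acetal ring is formed in step 6; ring C is formed in step 8.

Key step: step 8

Assumption: the sense of induction of the binaphthyl phosphoric acid in step 8 cannot be predicted with certainty for a new substrate class; the catalyst enantiomer used is the one leading to the (2R,3R) product, to be assigned by a pilot run.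

**Step 1**
Reactants: 1 1-(5-bromo-2,4-dihydroxyphenyl)ethan-1-one
Product: 2 1-[5-bromo-2-hydroxy-4-(triisopropylsilyloxy)phenyl]ethan-1-one
Conditions: iPr3SiCl (1.1 equiv), imidazole (2.2 equiv), DMF, 0 °C to 23 °C
Reagents that add atoms: triisopropylsilyl chloride, CC(C)[Si](Cl)(C(C)C)C(C)C
Why: Phenol O-silylation (silyl ether formation) should occur only at O4, because the 2-hydroxyl is held in a hydrogen bond to the ketone and is unreactive toward the bulky silyl chloride; no stereocentre is formed.

**Step 2**
Reactants: 2 1-[5-bromo-2-hydroxy-4-(triisopropylsilyloxy)phenyl]ethan-1-one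
Product: 5 1-[5-bromo-2-hydroxy-4-(triisopropylsilyloxy)phenyl]-2-hydroxyethan-1-one, via silyl enol ether 3 (not isolated), via silyloxy ketone 4 (not isolated)
Conditions: Me3SiOTf (2.3 equiv), Et3N (3 equiv), CH2Cl2, 0 °C; then mCPBA (1.05 equiv), CH2Cl2, −20 °C to 0 °C; then 1 M aq. HCl, THF, 0 °C
Reagents that add atoms: 3-chloroperbenzoic acid (mCPBA), O=C(OO)c1cccc(Cl)c1
Why: Rubottom oxidation: soft enolisation gives the silyl enol ether, the peracid epoxidises this electron-rich alkene (no other alkene is present yet), the silyloxy epoxide rearranges to the α-silyloxy ketone, and dilute acid removes both trimethylsilyl groups while the triisopropylsilyl ether survives; no stereocentre is formed.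

**Step 3**
Reactants: 5 1-[5-bromo-2-hydroxy-4-(triisopropylsilyloxy)phenyl]-2-hydroxyethan-1-one
Product: 6 2-hydroxy-1-[2-hydroxy-5-(3-methylbut-2-en-1-yl)-4-(triisopropylsilyloxy)phenyl]ethan-1-one
Conditions: tributyl(3-methylbut-2-en-1-yl)stannane (1.5 equiv), Pd(PPh3)4 (5 mol%), DMF, 90 °C
Reagents that add atoms: tributyl(3-methylbut-2-en-1-yl)stannane, CCCC[Sn](CCCC)(CCCC)CC=C(C)C
Why: Stille cross-coupling of the aryl bromide with the allylic stannane should give the linear prenyl arene by reductive elimination at the less hindered allyl terminus, and the neutral conditions tolerate the free ketol and phenol.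

**Step 4**
Reactants: 7 3-bromo-4-hydroxybenzaldehyde
Product: 8 3-bromo-4-(tert-butyldimethylsilyloxy)benzaldehyde
Conditions: tBuMe2SiCl (1.1 equiv), imidazole (2.2 equiv), CH2Cl2, 23 °C
Reagents that add atoms: tert-butyldimethylsilyl chloride, CC(C)(C)[Si](C)(C)Cl
Why: Standard phenol O-silylation (silyl ether formation); the silyl ether later keeps the ring B acetal from ionising before the key step.

**Step 5**
Reactants: 8 3-bromo-4-(tert-butyldimethylsilyloxy)benzaldehyde
Product: 9 4-(tert-butyldimethylsilyloxy)-3-(3-methylbut-2-en-1-yl)benzaldehyde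
Conditions: tributyl(3-methylbut-2-en-1-yl)stannane (1.3 equiv), Pd(PPh3)4 (5 mol%), toluene, 100 °C
Reagents that add atoms: tributyl(3-methylbut-2-en-1-yl)stannane, CCCC[Sn](CCCC)(CCCC)CC=C(C)C
Why: Stille cross-coupling; the bromide is activated by the para-formyl group, and the non-polar solvent keeps the aryl silyl ether intact.

**Step 6**
Reactants: 6 2-hydroxy-1-[2-hydroxy-5-(3-methylbut-2-en-1-yl)-4-(triisopropylsilyloxy)phenyl]ethan-1-one; 9 4-(tert-butyldimethylsilyloxy)-3-(3-methylbut-2-en-1-yl)benzaldehyde
Product: 11 rac-2-[4-(tert-butyldimethylsilyloxy)-3-(3-methylbut-2-en-1-yl)phenyl]-7-(3-methylbut-2-en-1-yl)-8-(triisopropylsilyloxy)-4H-1,3-benzodioxepin-5-one, via dimethyl acetal 10 (not isolated)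
Conditions: 9, HC(OMe)3 (1.5 equiv), pyridinium p-toluenesulfonate (2 mol%), MeOH, 23 °C, then evaporation; 6 (1.0 equiv), pyridinium p-toluenesulfonate (5 mol%), CH2Cl2, 5 Å molecular sieves, 23 °C; chromatography on Et3N-deactivated silica
Reagents that add atoms: none
Why: Acid-catalysed transacetalisation: the dimethyl acetal exchanges first with the primary ketol hydroxyl and then with the ortho-phenol, ring closure being driven by uptake of methanol on the sieves, while the weak acid should not enolise the ketone, so the acetal should not rearrange; the acetal carbon forms racemic, which does not matter because it is planarised in step 8.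

**Step 7**
Reactants: 11 rac-2-[4-(tert-butyldimethylsilyloxy)-3-(3-methylbut-2-en-1-yl)phenyl]-7-(3-methylbut-2-en-1-yl)-8-(triisopropylsilyloxy)-4H-1,3-benzodioxepin-5-one
Product: 12 rac-8-hydroxy-2-[4-hydroxy-3-(3-methylbut-2-en-1-yl)phenyl]-7-(3-methylbut-2-en-1-yl)-4H-1,3-benzodioxepin-5-one
Conditions: Bu4NF (2.2 equiv), AcOH (2.4 equiv), THF, 0 °C to 23 °C; pH 7 phosphate buffer work-up, used without delay
Reagents that add atoms: none
Why: Fluoride-mediated cleavage of both aryl silyl ethers; the acetic acid buffer releases the phenols and not the phenoxides, so the acetal, which ionises only under acid or through the 4'-phenoxide, should stay intact.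

**Step 8**
Reactants: 12 rac-8-hydroxy-2-[4-hydroxy-3-(3-methylbut-2-en-1-yl)phenyl]-7-(3-methylbut-2-en-1-yl)-4H-1,3-benzodioxepin-5-one
Product: 15 lespeflorin B1 (2R,3R)-3,7-dihydroxy-2-[4-hydroxy-3-(3-methylbut-2-en-1-yl)phenyl]-6-(3-methylbut-2-en-1-yl)-2,3-dihydro-4H-chromen-4-one, via quinone methide ketol 13 (not isolated), via quinone methide enediol 14 (not isolated)
Conditions: enantiopure 3,3'-bis(2,4,6-triisopropylphenyl)-1,1'-binaphthyl-2,2'-diyl hydrogen phosphate (10 mol%), toluene, 4 Å molecular sieves, 0 °C to 23 °C, stopped at full conversion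
Reagents that add atoms: none
Why: Proposed new method: the phosphoric acid protonates the alkyl acetal oxygen of 12 while its phosphoryl oxygen accepts the proton of the ring B 4'-hydroxyl, so the C2–O3 bond ionises to the neutral aryloxy para-quinone methide 13 (the racemic acetal centre is erased), the freed ketol enolises to the (Z)-enediol 14, and C3 of the enediol adds to the methide carbon C2 in an intramolecular 1,6-addition that rearomatises ring B. The closest known reaction types are the chiral phosphoric acid catalysed asymmetric 1,6-additions of carbon nucleophiles to para-quinone methides generated in situ from para-hydroxybenzyl alcohols, and the Petasis–Ferrier and aza-Petasis–Ferrier O-to-C rearrangements of cyclic acetals through oxocarbenium or iminium and enol partners. Ring C closes in a 6-(enolendo)-exo-trig mode while the seven-membered acetal ring opens, a net ring contraction by 1,3-shift of C2 from oxygen to carbon. C2 is set by the catalyst, which bridges the quinone methide carbonyl and the enediol hydroxyl in a hydrogen-bonded transition state and exposes one face of the methide carbon; C3 is set relative to C2 by a half-chair transition state in which ring B and the C3 hydroxyl of the (Z)-enediol are both pseudo-equatorial, which is also the more stable trans arrangement. The step needs attack through C3 and not C4 of the enediol, secured because only C3 attack develops a C4 oxocarbenium stabilised by the ortho- and para-oxygens of ring A and leads to the conjugated aryl ketone, and it needs productive cleavage of C2–O3 and not C2–O1, secured because the alternative ionisation is reversible and can close no six-membered ring. The weak acid, the low temperature and the absence of any oxidant should leave the two prenyl groups and the free phenols untouched.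

**Compound list**
1 | 1-(5-bromo-2,4-dihydroxyphenyl)ethan-1-one | CC(=O)c1cc(Br)c(O)cc1O | starting material
2 | 1-[5-bromo-2-hydroxy-4-(triisopropylsilyloxy)phenyl]ethan-1-one | CC(=O)c1cc(Br)c(O[Si](C(C)C)(C(C)C)C(C)C)cc1O | intermediate
3 | {1-[5-bromo-4-(triisopropylsilyloxy)-2-(trimethylsilyloxy)phenyl]ethenyloxy}trimethylsilane (silyl enol ether) | C=C(O[Si](C)(C)C)c1cc(Br)c(O[Si](C(C)C)(C(C)C)C(C)C)cc1O[Si](C)(C)C | intermediate (not isolated)
4 | 1-[5-bromo-4-(triisopropylsilyloxy)-2-(trimethylsilyloxy)phenyl]-2-(trimethylsilyloxy)ethan-1-one (silyloxy ketone) | C[Si](C)(C)OCC(=O)c1cc(Br)c(O[Si](C(C)C)(C(C)C)C(C)C)cc1O[Si](C)(C)C | intermediate (not isolated)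
5 | 1-[5-bromo-2-hydroxy-4-(triisopropylsilyloxy)phenyl]-2-hydroxyethan-1-one | OCC(=O)c1cc(Br)c(O[Si](C(C)C)(C(C)C)C(C)C)cc1O | intermediate
6 | 2-hydroxy-1-[2-hydroxy-5-(3-methylbut-2-en-1-yl)-4-(triisopropylsilyloxy)phenyl]ethan-1-one | OCC(=O)c1cc(CC=C(C)C)c(O[Si](C(C)C)(C(C)C)C(C)C)cc1O | intermediate
7 | 3-bromo-4-hydroxybenzaldehyde | O=Cc1ccc(O)c(Br)c1 | starting material
8 | 3-bromo-4-(tert-butyldimethylsilyloxy)benzaldehyde | O=Cc1ccc(O[Si](C)(C)C(C)(C)C)c(Br)c1 | intermediate
9 | 4-(tert-butyldimethylsilyloxy)-3-(3-methylbut-2-en-1-yl)benzaldehyde | O=Cc1ccc(O[Si](C)(C)C(C)(C)C)c(CC=C(C)C)c1 | intermediate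
10 | tert-butyl[4-(dimethoxymethyl)-2-(3-methylbut-2-en-1-yl)phenoxy]dimethylsilane (dimethyl acetal) | COC(OC)c1ccc(O[Si](C)(C)C(C)(C)C)c(CC=C(C)C)c1 | intermediate (not isolated)
11 | rac-2-[4-(tert-butyldimethylsilyloxy)-3-(3-methylbut-2-en-1-yl)phenyl]-7-(3-methylbut-2-en-1-yl)-8-(triisopropylsilyloxy)-4H-1,3-benzodioxepin-5-one | O=C1COC(c2ccc(O[Si](C)(C)C(C)(C)C)c(CC=C(C)C)c2)Oc2cc(O[Si](C(C)C)(C(C)C)C(C)C)c(CC=C(C)C)cc21 | intermediate
12 | rac-8-hydroxy-2-[4-hydroxy-3-(3-methylbut-2-en-1-yl)phenyl]-7-(3-methylbut-2-en-1-yl)-4H-1,3-benzodioxepin-5-one | O=C1COC(c2ccc(O)c(CC=C(C)C)c2)Oc2cc(O)c(CC=C(C)C)cc21 | intermediate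
13 | 4-{[5-hydroxy-2-(hydroxyacetyl)-4-(3-methylbut-2-en-1-yl)phenoxy]methylidene}-2-(3-methylbut-2-en-1-yl)cyclohexa-2,5-dien-1-one (quinone methide ketol, either alkene geometry) | O=C1C=CC(=COc2cc(O)c(CC=C(C)C)cc2C(=O)CO)C=C1CC=C(C)C | intermediate (not isolated)
14 | 4-{[2-((Z)-1,2-dihydroxyethenyl)-5-hydroxy-4-(3-methylbut-2-en-1-yl)phenoxy]methylidene}-2-(3-methylbut-2-en-1-yl)cyclohexa-2,5-dien-1-one (quinone methide enediol) | O=C1C=CC(=COc2cc(O)c(CC=C(C)C)cc2/C(O)=C/O)C=C1CC=C(C)C | intermediate (not isolated)
15 | lespeflorin B1, (2R,3R)-3,7-dihydroxy-2-[4-hydroxy-3-(3-methylbut-2-en-1-yl)phenyl]-6-(3-methylbut-2-en-1-yl)-2,3-dihydro-4H-chromen-4-one | CC(C)=CCc1cc([C@H]2Oc3cc(O)c(CC=C(C)C)cc3C(=O)[C@@H]2O)ccc1O | target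

**Step count and risks**
Total steps: 8. Longest linear sequence: 6 steps (1 → 2 → 5 → 6 → 11 → 12 → 15).

Steps most likely to fail:

1. Step 8 (labelled as a proposed new method). The process risks are poor facial discrimination at the quinone methide carbon, slow enolisation of the ketol, and background closure without the catalyst, which would erode the enantiomeric purity. The fallback uses known reaction types, sets out from 6 and 9 and comes back to the route at 15. A direct catalytic asymmetric aldol addition of the α-hydroxy aryl ketone 6 to aldehyde 9 (dinuclear zinc catalyst from Et2Zn and the ProPhenol ligand enantiomer that gives the 2R ketol, one further equivalent of Et2Zn for the phenol, THF, 4 Å molecular sieves, −20 °C) should give the syn diol (2R,3S)-3-[4-(tert-butyldimethylsilyloxy)-3-(3-methylbut-2-en-1-yl)phenyl]-2,3-dihydroxy-1-[2-hydroxy-5-(3-methylbut-2-en-1-yl)-4-(triisopropylsilyloxy)phenyl]propan-1-one F1. An intramolecular Mitsunobu reaction (PPh3, diisopropyl azodicarboxylate, THF, 0 °C) should then close ring C by attack of the ortho-phenol on the benzylic carbinol with inversion, giving the trans bis-silyl ether (2R,3R)-2-[4-(tert-butyldimethylsilyloxy)-3-(3-methylbut-2-en-1-yl)phenyl]-3-hydroxy-6-(3-methylbut-2-en-1-yl)-7-(triisopropylsilyloxy)-2,3-dihydro-4H-chromen-4-one F2. Desilylation with Bu4NF/AcOH in THF at 0 °C should give 15.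

2. Step 6. The process risks are an unfavourable equilibrium for closing the seven-membered mixed aryl alkyl acetal (acyclic mixed acetals or oligomers instead) and acid-promoted rearrangement before the chiral catalyst is present. The fallback sets out from 6 and 10 (made from 9 as in step 6) and comes back at 11; it forms the difficult aryl O–C bond irreversibly under base. Acetyl chloride (CH2Cl2, 0 °C) should convert 10 into the α-chloro ether tert-butyl{4-[chloro(methoxy)methyl]-2-(3-methylbut-2-en-1-yl)phenoxy}dimethylsilane F3. This alkylates the phenol of 6 (iPr2NEt, CH2Cl2, 0 °C) to the acyclic mixed acetal 1-[2-{[4-(tert-butyldimethylsilyloxy)-3-(3-methylbut-2-en-1-yl)phenyl](methoxy)methoxy}-5-(3-methylbut-2-en-1-yl)-4-(triisopropylsilyloxy)phenyl]-2-hydroxyethan-1-one F4. If the primary hydroxyl is alkylated instead, the regioisomeric mixed acetal converges on the same product. Pyridinium p-toluenesulfonate with 5 Å molecular sieves then closes the ring by intramolecular exchange with loss of methanol to give 11.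

3. Step 3. The process risks are slow oxidative addition at the electron-rich bromide flanked by the bulky silyl ether, protodebromination, and allyl transposition to the branched (1,1-dimethylallyl) isomer. The fallback changes the order of events and the oxidation method, sets out from 1 and comes back at 6. Stille coupling on the unhindered bromide 1 (same stannane, Pd(PPh3)4, DMF, 90 °C) should give 1-[2,4-dihydroxy-5-(3-methylbut-2-en-1-yl)phenyl]ethan-1-one F5. Selective O4 silylation (iPr3SiCl, imidazole, DMF) should give 1-[2-hydroxy-5-(3-methylbut-2-en-1-yl)-4-(triisopropylsilyloxy)phenyl]ethan-1-one F6. The ketone is then hydroxylated through its sodium enolate (NaN(SiMe3)2, 2.2 equiv, THF, −78 °C; then 2-(phenylsulfonyl)-3-phenyloxaziridine), an oxidant that does not attack the prenyl alkene, to give 6.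

**Further compounds**
F1 | step 8 | (2R,3S)-3-[4-(tert-butyldimethylsilyloxy)-3-(3-methylbut-2-en-1-yl)phenyl]-2,3-dihydroxy-1-[2-hydroxy-5-(3-methylbut-2-en-1-yl)-4-(triisopropylsilyloxy)phenyl]propan-1-one | O=C(c1cc(CC=C(C)C)c(O[Si](C(C)C)(C(C)C)C(C)C)cc1O)[C@H](O)[C@@H](O)c1ccc(O[Si](C)(C)C(C)(C)C)c(CC=C(C)C)c1
F2 | step 8 | (2R,3R)-2-[4-(tert-butyldimethylsilyloxy)-3-(3-methylbut-2-en-1-yl)phenyl]-3-hydroxy-6-(3-methylbut-2-en-1-yl)-7-(triisopropylsilyloxy)-2,3-dihydro-4H-chromen-4-one | CC(C)=CCc1cc([C@H]2Oc3cc(O[Si](C(C)C)(C(C)C)C(C)C)c(CC=C(C)C)cc3C(=O)[C@@H]2O)ccc1O[Si](C)(C)C(C)(C)C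
F3 | step 6 | tert-butyl{4-[chloro(methoxy)methyl]-2-(3-methylbut-2-en-1-yl)phenoxy}dimethylsilane | COC(Cl)c1ccc(O[Si](C)(C)C(C)(C)C)c(CC=C(C)C)c1
F4 | step 6 | 1-[2-{[4-(tert-butyldimethylsilyloxy)-3-(3-methylbut-2-en-1-yl)phenyl](methoxy)methoxy}-5-(3-methylbut-2-en-1-yl)-4-(triisopropylsilyloxy)phenyl]-2-hydroxyethan-1-one | COC(Oc1cc(O[Si](C(C)C)(C(C)C)C(C)C)c(CC=C(C)C)cc1C(=O)CO)c1ccc(O[Si](C)(C)C(C)(C)C)c(CC=C(C)C)c1
F5 | step 3 | 1-[2,4-dihydroxy-5-(3-methylbut-2-en-1-yl)phenyl]ethan-1-one | CC(=O)c1cc(CC=C(C)C)c(O)cc1O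
F6 | step 3 | 1-[2-hydroxy-5-(3-methylbut-2-en-1-yl)-4-(triisopropylsilyloxy)phenyl]ethan-1-one | CC(=O)c1cc(CC=C(C)C)c(O[Si](C(C)C)(C(C)C)C(C)C)cc1O
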